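5 questions stand here: which of 4 flasks gives the most G at 6.0 min, and what each gives.

| flask | Q | D | remark | time |
|---|---|---|---|---|
| red | 0.010 M | 5 equiv | run made earlier |  |
| violet | 0.0050 M | 5 equiv | run made earlier |  |
| grey | 0.0075 M | 5 equiv | run made earlier |  |
| teal | 0.010 M | 7.5 equiv | run made earlier |  |
| midnight | 0.010 M | 5.00 equiv (fed, over 4.0 min) | all else is in the flask from the start; the feed brings no volume worth counting | 6.0 min |
| dusk | 0.010 M | 5.00 equiv (fed, over 1.0 min) | all else is in the flask from the start; the feed brings no volume worth counting | 6.0 min |
| dawn | 0.010 M | 5.00 equiv | everything together at the start | 6.0 min |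
| autumn | 0.010 M (fed, over 4.0 min) | 5.00 equiv | all else is in the flask from the start; the feed brings no volume worth counting | 6.0 min |

| run | time / min | G / % |
|---|---|---|
| red | 1.33 | 38.3 |
| red | 2.50 | 52.5 |
| red | 4.00 | 65.5 |
| red | 5.00 | 69.3 |
| red | 6.00 | 73.4 |
| violet | 0.500 | 12.6 |
| violet | 0.833 | 19.8 |
| violet | 1.50 | 29.8 |
| violet | 3.00 | 46.7 |
| violet | 6.00 | 60.5 |
| grey | 0.500 | 16.6 |
| grey | 0.833 | 24.1 |
| grey | 1.50 | 34.5 |
| grey | 3.00 | 51.6 |
| grey | 6.00 | 68.3 |
| teal | 1.33 | 47.2 |
| teal | 2.50 | 63.6 |
| teal | 4.00 | 74.4 |
| teal | 5.00 | 77.7 |
| teal | 6.00 | 80.3 |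

(standard deviation of a reading: 1 percentage point)

- the flask that comes out highest in amount of G, in percent of the Q charged, or "all alike" when all lie within 1.5 percentage points (midnight / dusk / dawn / autumn / all alike)
- G at the end, in percent of the Q charged, midnight
- G at the end, in percent of the Q charged, dusk
- G at the end, in percent of the Q charged, dawn
- G at the end, in percent of the Q charged, autumn

- a species is counted by the Q in it: one E or X counts as two
- amounts and yields of G count E and J too
- given per volume of solution although it is solid: J
- what may be going on: Q + D <-> Z; Z -> G; Q + G <-> E; J <-> G; 2 Q -> X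
- in an amount of G, one E counts as one G

We read a time constant first. Red's first reading of G, taken as pseudo-first-order, gives k = 0.363 min⁻¹, which we hold as a reading of the life of Q at full D, 2.75 min. Teal, with more D, stands at 47.2% against red's 38.3% at that time, so k rises with cD.

Our carried quantity is the parity time, the feed time divided by the equivalents of D: the moment when the D delivered equals the Q charged. Until then the D delivered falls short of the Q charged, so D is the limiting reagent of that stretch. For midnight it is 0.800 min, for dusk 0.200 min; dawn has everything in at the start, and autumn has its D there from the start.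

Now midnight in slow motion. In midnight's first instants cD is near zero, and Q faces the pairing to X. If k grows in proportion to delivered D, we estimate that midnight reaches parity with hardly any of Q served by D, while dawn serves ten times that in the same time. In the middle, halfway through midnight's feed, the same proportion puts the life of Q at 5.50 min. We take the pairing to X as going with cQ squared and the route through D with cQ times cD. Near the end red's curve is slow: it gains 7.9 percentage points over its last 2.00 min. The readings hold G alone, so we put no number on X. We commit to an order: dawn, which is red's recipe at 73.4%, above dusk, above midnight, and midnight lower than a plain delay gives.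

The forecast names dawn, with 67% for midnight, 71.5% for dusk, 73% for dawn and 61% for autumn, holding that “Feeding D only delays the curve.”

The flasks give 45.8% for midnight, 61.8% for dusk, 72.1% for dawn and 65.2% for autumn, so dawn leads.

    Q + D ⇌ Z (K = 13.0 M⁻¹, k = 57.0 M⁻¹ s⁻¹)
    Z → G (k = 0.0210 s⁻¹)
    Q + G ⇌ E, settled at all times (K = 270 M⁻¹)
    J ⇌ G, rate k4*(cs4 - [G]) while solid is left; crystals form when [G] > cs4 (solubility = 5.40 mM, k = 2.10 s⁻¹)
    2 Q → X (k = 0.420 M⁻¹ s⁻¹)

In the flasks that hold their Q from the start, X climbs as G falls: at 6.00 min it stands at 13.7% in dawn, 25.3% in dusk with parity at 0.200 min, and 41.4% in midnight with parity at 0.800 min. Midnight already holds 40.0% of X at 3.00 min. The neighbour, midnight with 0.0040 M of Q, keeps the same equivalents and feed time, so its parity stays 0.800 min. Its X is 32.7%, less than midnight's but more than dawn's. It ends with 16% of its Q free and G at 40.9%.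

The earlier runs and the new flask come from a simulation for an exercise, and the scatter is random.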